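The readings stem from a simulated flask with constants of no real substance, and the scatter is random.

**The readings.** At 30.0 min, Monday's flask, the one asked about, read 59% target, down 5 percentage points from 15.0 min. Tuesday's flask, at half the loading, read 67% at 8.00 min and 67% at 20.0 min.

| setting | Monday's | Tuesday's | flask |
|---|---|---|---|
| solid substrate | 2 M | 1 M | 2.0 M |
| temperature | 80 °C | 80 °C | 80 °C |
| remark | the very flask that is asked about, followed so far | run made earlier |  |
| time |  |  | 50 min |

| run | time / min | target / % |
|---|---|---|
| Monday's | 5.00 | 26 |
| Monday's | 10.0 | 56 |
| Monday's | 15.0 | 64 |
| Monday's | 20.0 | 64 |
| Monday's | 25.0 | 62 |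
| Monday's | 30.0 | 59 |
| Tuesday's | 1.33 | 6 |
| Tuesday's | 4.00 | 43 |
| Tuesday's | 8.00 | 67 |
| Tuesday's | 10.0 | 67 |
| Tuesday's | 15.0 | 68 |
| Tuesday's | 20.0 | 67 |

(each reading ± 1.5 percentage points)

- percent here means solid substrate units held: one self-condensation product counts as two
- solid substrate is a solid; its amount is given per volume of the solution
- target taken out counts as made
- the numbers in the tables scatter by 1.5 percentage points (one standard deviation)
- steps under discussion: starting material <-> target; starting material <-> isomer of the product; target <-> isomer of the product; 2 starting material -> self-condensation product; solid substrate <-> starting material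
- at the start none of the solid substrate is in solution
- the earlier runs do not show what temperature does; that part of a forecast is a guess

- north: change nothing and wait 1.5 h more
- north-west: at 50 min take out 90% of the target then present, then wait 1.5 h
- south: at 50 min raise the temperature by 10 K, then wait 1.5 h

- target, in percent of the solid substrate first charged, at 50 min
- what to do for the largest gain in target; "none" if nothing gains more than 2 percentage points (north / north-west / south / none)
- target present, with what was taken out counted in, in percent of the solid substrate first charged, after north-west
- target present, with what was taken out counted in, in percent of the solid substrate first charged, after south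

**Turned round.** I asked what would make the removal useless. Let P be the target at 50 min. I assumed a second-order fall and extended the rise of 1/P over Monday's readings, which gave P = 53.4%. Removal would leave 5.34% of target beside the reserve R, the starting material and isomer of the product in solution. Tuesday's readings had levelled by 8.00 min, far shorter than the wait of 1.5 h, so I let the thinned pool refill to a target share f of at least Tuesday's reading of 67%, and I set the drain aside. The critical reserve R_c is the reserve at which the refill just gains the margin: margin plus target left, divided by f, less target left. It came to 5.62%. "None" therefore needed target at 90.5% of the pool or more. A floor on f does not exclude that, so my choice of north-west was a judgement.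

**The forecast.** It gave 51.5%, lower than my P, chose north-west, and gave 62% and 23%, reading the fall as “second-order, irreversible self-condensation as the drain”.

**The flask.** The asked flask held 57.8% at 50 min. The best choice was north-west, gaining 9.7 points, with 67.5% after north-west and 28.8% after south. Its R was 15.6%, above the R_c of 5.83% reckoned on this target.

    starting material ⇌ target (K = 12.0, k = 0.00790 s⁻¹, Ea = 94.0 kJ mol⁻¹, ΔH = −35.0 kJ mol⁻¹)
    starting material ⇌ isomer of the product (K = 2.30, k = 0.00330 s⁻¹, Ea = 93.0 kJ mol⁻¹, ΔH = 31.0 kJ mol⁻¹)
    target ⇌ isomer of the product (k = 0.00400 s⁻¹, Ea = 105 kJ mol⁻¹)
    2 starting material → self-condensation product (k = 0.00410 M⁻¹ s⁻¹, Ea = 74.0 kJ mol⁻¹)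
    solid substrate ⇌ starting material, rate k5*(cs5 - [starting material]) while solid is left; crystals form when [starting material] > cs5 (solubility = 0.670 M, k = 0.00740 s⁻¹)
    (constants at 80 °C)

**Cooler neighbour.** At 65 °C, the same flask held 63.2% target and R = 7.44% at 50.0 min. With f carried over from 80 °C, R_c became 6.10%, so its R stood above R_c by 1.3 points.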